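The readings were computed with constants of no real substance; noise was put on by code.

1. Carry one number from the dawn run, the very flask asked about: the split, c(target)/c(starting material), read at 50.0 s.
2. Test its inputs first. A target reading off by 0.3 percentage points moves the split by 0.00371.
3. The same error in starting material moves it by 8.78 × 10⁻⁴, less. So know the target reading well.
4. Dosing time and precatalyst are not terms of this quotient, so this test says nothing of their effect on the flask.
5. Now read it: 0.236 is the split, target over starting material at the last reading.
6. The two readings sum to 99.9%, so take target as split/(1+split) of the charge.
7. Check the drift. At 15.0 s the split read 0.265; the fall of 0.0288 exceeds the 0.00758 that the scatter of the target reading gives there.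
8. My own reckoning: the split is moving, so don't treat two flat readings as a lasting hold.

in all of them: starting material 10 mM (fed, over 30 s); precatalyst 50 µM

| flask | coupling partner | second substrate | remark | time |
|---|---|---|---|---|
| dawn | 30 mM | 20 mM | the very flask that is asked about, followed so far |  |
| flask | 30.0 mM | 20.0 mM |  | 4.0 min |

- dawn (time / s: target / %, starting material / %): 10.0: 6.8, 26.6; 15.0: 10.5, 39.6; 30.0: 19.4, 80.8; 50.0: 19.1, 80.8

(readings scatter by 0.3 percentage points)

- percentages count the whole charge, also what has not yet gone in

- time up to 4.0 min at which target stands highest
- the amount of target, in percent of the starting material charged, at that time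
- earliest time at which at least nineteen twentieths of that best amount are there, in min
- latest time at which they still are, in min

The forecast puts the best at 19.3% at 0.5 min, with the band opening at 0.46 min and shutting at 4 min; its ground is that at the end of the feed “everything freezes”.

The flask gives 20.6% at 0.602 min, and the band runs from 0.503 min to 0.803 min.

    starting material + coupling partner + catalyst ⇌ catalyst + target (K = 22.0 M⁻¹, k = 65000 M⁻² s⁻¹)
    second substrate + coupling partner + catalyst → catalyst + second product (k = 58000 M⁻² s⁻¹)
    precatalyst → catalyst (k = 0.300 s⁻¹)

The flask parts from the forecast at the shutting time. By 4.00 min the flask's split is 0.186, below the dawn reading, with 8.45 mM of coupling partner left. Divide the two: 22.0 M⁻¹, the equilibrium constant K1. Multiply by the 49.8 mM of partner left in the neighbour flask charged with 75 mM: its split comes to 1.10, so target to 52.3%, and that flask stores 52.3%. Take away the return of target to starting material and coupling partner, and the flask's highest target goes from 20.6% to 93.8%.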